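All runs are simulated for an exercise; the scatter is artificial.

in all of them: nucleophile 0.0312 M (fed, over 8.0 min)

| charge | electrophile | remark | time |
|---|---|---|---|
| alpha | 0.024 M | the very flask that is asked about, followed so far |  |
| zeta | 0.048 M | run made earlier |  |
| flask | 0.024 M |  | 8.0 min |

| run | time / min | electrophile / % | target / % |
|---|---|---|---|
| alpha | 0.250 | 99.4 | 0.3 |
| alpha | 0.417 | 99.3 | 0 |
| alpha | 0.667 | 98.7 | 1.0 |
| alpha | 1.33 | 98.4 | 2.4 |
| alpha | 2.00 | 95.3 | 4.0 |
| alpha | 3.00 | 91.1 | 8.6 |
| zeta | 0.500 | 99.9 | 0.5 |
| zeta | 1.50 | 98.6 | 2.0 |
| zeta | 3.00 | 92.3 | 6.6 |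
| zeta | 4.00 | 89.6 | 11.3 |
| zeta | 6.00 | 81.7 | 17.0 |
| zeta | 8.00 | 75.5 | 25.2 |

(standard deviation of a reading: 0.5 percentage points)
- steps thought possible: electrophile + nucleophile -> acid set free + target; nucleophile + acid set free <-> protonated nucleophile; acid set free + target -> side product; nucleophile <-> dormant form
- the earlier runs do not show how much of nucleophile is bound; that part of a forecast is a guess
1. part of the electrophile that has reacted at 8.0 min
2. share of free nucleophile in free nucleophile and protonated nucleophile together, at 8.0 min

- I read the slowness of alpha, with 8.6% target at 3.00 min, through two times: the dosing time 8.0 min and the life of a free nucleophile among electrophile.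
- Each turnover takes one nucleophile into target, and the acid set free can take a second as protonated nucleophile, so I price a turnover at two; late in zeta the feed is 0.00390 M min⁻¹ and the target gain, read with scatter, is 0.00197 M min⁻¹, so this reading puts the feed at twice that gain.
- In zeta, electrophile and target at 8.00 min add up to 101%, so I give the side product no time of its own.
- That gain, with mid-interval [electrophile] and [nucleophile] (fed less two per turnover), gives for alpha's charge 2.81 min as the capture time τ, the pseudo-first-order life of free nucleophile.
- The dose lasts longer, 2.85 τ, so in my reckoning, with [electrophile] held, [nucleophile] climbs exponentially towards feed times τ, and the rest of what was fed counts as spent in pairs.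
- That gives 43.5% reacted; since [electrophile] falls, I rerun it with its mean, τ becoming 3.59 min, and commit to 38.9% and, guessing full binding, a free share of 57.2%.
- The forecast, below my reacted part, says 37.5% and 59%, adding “only inferred, because the runs never measure binding”.
- The flask gives 36.9% and 56.7%.

    electrophile + nucleophile → acid set free + target (k = 0.130 M⁻¹ s⁻¹)
    nucleophile + acid set free ⇌ protonated nucleophile, settled at all times (K = 14000 M⁻¹)
    acid set free + target → side product (k = 0.0770 M⁻¹ s⁻¹)
    nucleophile ⇌ dormant form (K = 0.510, k = 7.30 × 10⁻⁴ s⁻¹)

- In this flask the first step ran late, with 2.4% of its turnover done at 0.800 min and half by 4.77 min, while protonated nucleophile reached 0.00880 M at 8.00 min beside 0.00885 M target; dormant form then held 0.00201 M, which τ does not count, and my reacted part stands 2 percentage points above.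
- With 0.041 M electrophile, τ scales to 1.65 min, the mean-[electrophile] value is 1.94 min, and the same reckoning gives 29.0%; that flask gives 27.7%.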